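- In a one-step world, starting material and partner would simply give target. This flask has side roads, so I began with the problem as it stood:

- birch: starting material 0.80 M; partner 0.960 M; temperature 35 °C; time 5.0 h
- maple: starting material 0.80 M; partner 0.960 M; temperature 55 °C; time 5.0 h

    starting material + partner → intermediate + by-product (k1 = 0.014 L mol⁻¹ min⁻¹, Ea1 = 71.0 kJ mol⁻¹)
    intermediate ⇌ target (K2 = 0.68, k2 = 0.036 min⁻¹, Ea2 = 96.0 kJ mol⁻¹, ΔH2 = −54.0 kJ mol⁻¹)
    intermediate ⇌ isomer of the product (K3 = 3.1, k3 = 0.015 min⁻¹, Ea3 = 99.0 kJ mol⁻¹, ΔH3 = −9.00 kJ mol⁻¹)
    partner ⇌ dormant form (K4 = 0.42, k4 = 0.0081 min⁻¹, Ea4 = 108 kJ mol⁻¹, ΔH4 = −25.0 kJ mol⁻¹)
    starting material + target → side product (k5 = 0.11 L mol⁻¹ min⁻¹, Ea5 = 58.0 kJ mol⁻¹)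
    partner → decomposed reagent (k6 = 0.0093 min⁻¹, Ea6 = 85.0 kJ mol⁻¹)
    (constants at 35 °C)

- percentages count the starting material that a species holds: one side product counts as two
- the constants hold at 35 °C; other temperatures follow from the activation energies and enthalpies

1. which of the two there is more of at the end, counted by the starting material in each, birch (target / side product)
2. which of the two there is more of at the end, counted by the starting material in each, maple (target / side product)
3. final target, as a percentage of the starting material charged, in birch
4. final target, as a percentage of the starting material charged, in maple

- I wrote the balance of starting material, the smaller charge. Every part of it ends unreacted, in side product, or in what I called the pool: intermediate, target and isomer together.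
- In maple the step to target relaxes in 0.311 min and the step to isomer in 0.0522 h, both shorter than 5.0 h . So I treated the pool as a pre-equilibrium, and I assumed the same for birch.
- With a and b the equilibrium constants to target and isomer, the target's share of the pool is φ = a/(1 + a + b). On that assumption φ in birch was 14.2 %. At 55 °C a fell to 0.188 and b to 2.50, so the share in maple was 5.10 %.
- First way, for birch: I held starting material at half its charge. Partner then split between the productive step and decay, and I estimated that 0.361 M of it entered the pool.
- I put the side step's drain on the pool over the run at an exponent of 1.88, which by my estimate left 0.163 M and target at 2.89 %.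
- Second way, for birch: starting material leaves by the first step and by the side step, and these balance when target equals the ratio of their rate constants times partner. With partner decaying, and partly dormant, to an estimated 0.0412 M, that level came to 0.005247 M, or 0.656 % of the charge.
- The two parted: the first way gave more than the second, by a factor of 4.41. I judged that the second way cheated, because it needs the pool to follow partner down, while the pool's estimated half-life under the drain, 1.85 h, is longer than partner's 1.2 h by decay alone in birch.
- I kept the first way. For maple it gave 0.289 M entering and 0.101 M left, so target at 0.642 %.
- By the same reckoning, counting two of starting material in each side product, the larger in birch was side product, and the larger in maple was side product.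
- The forecast also chose side product for birch and side product for maple. It put target at 3.5 % in birch (range 2 % to 6.5 %) and 0.9 % in maple (range 0.5 % to 1.8 %), higher than my figures in both flasks. Its ground for the fall was that “the exothermic equilibrium shrinks the target's share of the pool”.
- Birch ended at 1.70 % target against 58.3 % side product, and maple at 0.480 % against 70.2 %, so the forecast stood within the margin. With the other charge and the time held, moving birch's answer by 6 points took 2.78 M of partner. Maple's balance at the end left 10.1 % in the pool, and φ of that is 0.514 %.
- The neighbour, a flask like maple kept at 80 °C, has φ = 1.53 %. Its balance leaves 3.13 % in the pool, which gives 0.0480 % target; the run gave 0.0476 %.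

Its constants are assumed; the flask was simulated.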